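**Plan**
- Retrosynthesis: after removal of the O-protecting groups, the two CH2–CH= bonds inside the prenyl groups are cut. Each prenyl group is a benzylic CH2 on ring A joined to a 2-methylprop-1-enyl unit. Next the two ring-A C–CH2 bonds at C3' and C5' are cut, and last the C1'–C(=O) bond.
- Enabling feature: C3' and C5' are the only ring-A carbons ortho or para to the 2'- and 4'-hydroxyls, so a phenolic Mannich reaction places a one-carbon handle exactly there, and that handle can be turned into a benzylic bromide.
- Forward: the ring-B phenol is mesylated and a Friedel–Crafts acylation of resorcinol joins the chain. Twofold aminomethylation, acetylative amine exchange and HBr then give the bis(bromomethyl) diacetate. A twofold benzyl–alkenyl Suzuki coupling completes both prenyl groups, and base removes all three O-protecting groups.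
- No ring is formed; both benzene rings are bought. Gancaonin J has no stereocentre and no alkene with E/Z isomers, so there is no stereochemistry to set.

Key step: step 6

**Route**

Step 1
Reactants: 1 3-(4-hydroxyphenyl)propanoic acid
Product: 2 3-[4-(methanesulfonyloxy)phenyl]propanoic acid
Conditions: MsCl (1.5 equiv), 2 M aq. NaOH, THF, 0 °C to rt; then 2 M HCl to pH 2
Reagents that add atoms: methanesulfonyl chloride, CS(=O)(=O)Cl
Why: Schotten–Baumann O-sulfonylation of the phenoxide should give the aryl mesylate, while any mixed carboxylic–sulfonic anhydride formed at the carboxylate is hydrolysed again in the aqueous base.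

Step 2
Reactants: 2 3-[4-(methanesulfonyloxy)phenyl]propanoic acid; 3 resorcinol
Product: 4 1-(2,4-dihydroxyphenyl)-3-[4-(methanesulfonyloxy)phenyl]propan-1-one
Conditions: BF3·OEt2 (neat, as solvent and promoter), 85 °C; then aq. NaOAc
Reagents that add atoms: none
Why: Friedel–Crafts (Nencki-type) acylation of resorcinol with a free carboxylic acid should occur once, at C4 (para to one hydroxyl, ortho to the other), because the resulting ortho-hydroxy ketone is deactivated and the mesylated ring B is too electron-poor to close to an indanone.

Step 3
Reactants: 4 1-(2,4-dihydroxyphenyl)-3-[4-(methanesulfonyloxy)phenyl]propan-1-one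
Product: 6 1-[3,5-bis(dimethylaminomethyl)-2,4-dihydroxyphenyl]-3-[4-(methanesulfonyloxy)phenyl]propan-1-one, via 3'-mono-Mannich base 5 (not isolated)
Conditions: 37% aq. CH2O (5 equiv), 40% aq. Me2NH (5 equiv), EtOH, 75 °C
Reagents that add atoms: formaldehyde, C=O; dimethylamine, CNC
Why: The phenolic Mannich reaction should aminomethylate first C3' (between the two hydroxyls) and then C5', the only other position activated by them, while the mesylated ring B and, in the absence of acid, the ketone α-carbon stay untouched.

Step 4
Reactants: 6 1-[3,5-bis(dimethylaminomethyl)-2,4-dihydroxyphenyl]-3-[4-(methanesulfonyloxy)phenyl]propan-1-one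
Product: 7 1-[2,4-diacetoxy-3,5-bis(acetoxymethyl)phenyl]-3-[4-(methanesulfonyloxy)phenyl]propan-1-one
Conditions: Ac2O (neat), 110 °C
Reagents that add atoms: acetic anhydride, CC(=O)OC(C)=O
Why: Acetylative cleavage of a phenolic Mannich base: N-acetylation turns each dimethylamino group into an acylammonium leaving group that acetate displaces at the benzylic carbon, and both phenols are O-acetylated in the same pot; the temperature is kept below reflux and no acetate salt is added, to disfavour chromone formation at the 2'-acetoxy ketone.

Step 5
Reactants: 7 1-[2,4-diacetoxy-3,5-bis(acetoxymethyl)phenyl]-3-[4-(methanesulfonyloxy)phenyl]propan-1-one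
Product: 8 1-[2,4-diacetoxy-3,5-bis(bromomethyl)phenyl]-3-[4-(methanesulfonyloxy)phenyl]propan-1-one
Conditions: 33% HBr in AcOH, rt
Reagents that add atoms: hydrogen bromide, Br
Why: Acid-promoted nucleophilic substitution of the protonated benzylic acetates by bromide should give the bis(benzylic bromide), while the aryl acetates and the aryl mesylate have no such pathway and are not solvolysed in water-free acetic acid.

Step 6
Reactants: 8 1-[2,4-diacetoxy-3,5-bis(bromomethyl)phenyl]-3-[4-(methanesulfonyloxy)phenyl]propan-1-one; 9 2-methylprop-1-enylboronic acid pinacol ester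
Product: 11 1-[2,4-diacetoxy-3,5-bis(3-methylbut-2-enyl)phenyl]-3-[4-(methanesulfonyloxy)phenyl]propan-1-one, via 5'-prenyl 3'-bromomethyl monocoupled diacetate 10 (not isolated)
Conditions: 9 (3 equiv), Pd(PPh3)4 (10 mol %), anhydrous K3PO4 (finely ground, 4 equiv), 1,4-dioxane, 80 °C, argon
Reagents that add atoms: none
Why: Zerovalent palladium inserts into a benzylic C–Br bond by an SN2-like oxidative addition, the phosphate-activated boronate hands its 2-methylprop-1-enyl group to the divalent benzylpalladium bromide, and reductive elimination forms the CH2–CH= bond of a prenyl group, expected first at the less hindered C5' bromide (10) and then at C3'. The closest known reaction type is the Suzuki–Miyaura coupling of benzylic bromides with alkenylboronic esters, run here twice on one arene. No ring is closed and no stereocentre is created; the new alkene carries two identical methyl groups and so has no geometry to control, and because the alkene arrives intact as a vinyl unit only the linear prenyl isomer can form, with no O-alkylation and no reverse prenylation. The step needs chemoselectivity for the two benzylic C–Br bonds over the aryl acetates, the aryl mesylate and the enolisable ketone; this should come from the far faster oxidative addition at a benzylic bromide than at aryl C–O bonds under PPh3 ligation, and from the weak, poorly soluble anhydrous phosphate, which should leave the acetates in place. The benzylpalladium intermediate has no β-hydrogen, so β-hydride elimination cannot compete, and the excess of boronate should keep transmetalation ahead of benzylic homocoupling.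

Step 7
Reactants: 11 1-[2,4-diacetoxy-3,5-bis(3-methylbut-2-enyl)phenyl]-3-[4-(methanesulfonyloxy)phenyl]propan-1-one
Product: 12 Gancaonin J, 1-[2,4-dihydroxy-3,5-bis(3-methylbut-2-enyl)phenyl]-3-(4-hydroxyphenyl)propan-1-one
Conditions: KOH (10 equiv), MeOH/H2O (4:1), 65 °C, argon; then 1 M HCl to pH 5 at 0 °C
Reagents that add atoms: none
Why: Saponification of the two aryl acetates and base hydrolysis of the aryl mesylate should free all three phenols in one operation; the prenyl groups and the saturated ketone are inert to hydroxide, water intercepts any sulfene as methanesulfonate, and the cold, mild acidification avoids acid-induced chroman formation.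

**Compound list**
1 | 3-(4-hydroxyphenyl)propanoic acid | O=C(O)CCc1ccc(O)cc1 | starting material
2 | 3-[4-(methanesulfonyloxy)phenyl]propanoic acid | CS(=O)(=O)Oc1ccc(CCC(=O)O)cc1 | intermediate
3 | resorcinol | Oc1cccc(O)c1 | starting material
4 | 1-(2,4-dihydroxyphenyl)-3-[4-(methanesulfonyloxy)phenyl]propan-1-one | CS(=O)(=O)Oc1ccc(CCC(=O)c2ccc(O)cc2O)cc1 | intermediate
5 | 1-[3-(dimethylaminomethyl)-2,4-dihydroxyphenyl]-3-[4-(methanesulfonyloxy)phenyl]propan-1-one (3'-mono-Mannich base) | CN(C)Cc1c(O)ccc(C(=O)CCc2ccc(OS(C)(=O)=O)cc2)c1O | intermediate (not isolated)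
6 | 1-[3,5-bis(dimethylaminomethyl)-2,4-dihydroxyphenyl]-3-[4-(methanesulfonyloxy)phenyl]propan-1-one | CN(C)Cc1cc(C(=O)CCc2ccc(OS(C)(=O)=O)cc2)c(O)c(CN(C)C)c1O | intermediate
7 | 1-[2,4-diacetoxy-3,5-bis(acetoxymethyl)phenyl]-3-[4-(methanesulfonyloxy)phenyl]propan-1-one | CC(=O)OCc1cc(C(=O)CCc2ccc(OS(C)(=O)=O)cc2)c(OC(C)=O)c(COC(C)=O)c1OC(C)=O | intermediate
8 | 1-[2,4-diacetoxy-3,5-bis(bromomethyl)phenyl]-3-[4-(methanesulfonyloxy)phenyl]propan-1-one | CC(=O)Oc1c(CBr)cc(C(=O)CCc2ccc(OS(C)(=O)=O)cc2)c(OC(C)=O)c1CBr | intermediate
9 | 2-methylprop-1-enylboronic acid pinacol ester | CC(C)=CB1OC(C)(C)C(C)(C)O1 | starting material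
10 | 1-[2,4-diacetoxy-3-(bromomethyl)-5-(3-methylbut-2-enyl)phenyl]-3-[4-(methanesulfonyloxy)phenyl]propan-1-one | CC(C)=CCc1cc(C(=O)CCc2ccc(OS(C)(=O)=O)cc2)c(OC(C)=O)c(CBr)c1OC(C)=O | intermediate (not isolated)
11 | 1-[2,4-diacetoxy-3,5-bis(3-methylbut-2-enyl)phenyl]-3-[4-(methanesulfonyloxy)phenyl]propan-1-one | CC(C)=CCc1cc(C(=O)CCc2ccc(OS(C)(=O)=O)cc2)c(OC(C)=O)c(CC=C(C)C)c1OC(C)=O | intermediate
12 | Gancaonin J | CC(C)=CCc1cc(C(=O)CCc2ccc(O)cc2)c(O)c(CC=C(C)C)c1O | target

**Step count**
Total steps: 7. Longest linear sequence: 7 steps (1 → 2 → 4 → 6 → 7 → 8 → 11 → 12).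

**Steps most likely to fail**

Step 6. Transmetalation from the pinacol boronate may be slow under anhydrous phosphate. The benzylic bromides and the benzylpalladium species would then stay exposed to base and free phosphine for a long time. Loss of the ortho acetates with quinone-methide oligomerisation, benzylic homocoupling or alkylation of PPh3 could then outrun the second coupling. The fallback sets out from 8 and comes back at 11. It replaces the base-activated boron partner by a neutral tin partner in a Stille coupling: tributyl(2-methylprop-1-enyl)stannane, Pd2(dba)3 and tri(2-furyl)phosphine in THF at 60 °C, with no base in the flask. The benzylic CH2–CH= bonds are formed as before, and no new compound arises (F0).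

Step 3. The second aminomethylation at C5' may stall once C3' is substituted, or forcing conditions may bring aminomethylation at the ketone α-carbon into play. The fallback sets out from 4 and comes back at 7. The two carbons are introduced at the aldehyde oxidation level by a twofold Duff formylation (hexamethylenetetramine, CF3CO2H, 90 °C; then aq. HCl). Its benzylamine-type intermediates keep the ring electron-rich until hydrolysis, and it should give 2,4-dihydroxy-5-{3-[4-(methanesulfonyloxy)phenyl]propanoyl}benzene-1,3-dicarbaldehyde F1. Selective reduction of the two aldehydes beside the chelated aryl ketone with NaBH(OAc)3 in THF should give the 3',5'-bis(hydroxymethyl) ketone F2. Acetylation with Ac2O, pyridine and catalytic DMAP at 0 °C to rt returns the tetraacetate 7.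

Step 4. Hot acetic anhydride with the amine present may drive a Kostanecki–Robinson-type cyclisation of the 2'-acetoxy ketone to a chromone, or the exchange at the crowded C3' position may remain incomplete. The fallback sets out from 6 and comes back at 7. Quaternisation with MeI in acetone at rt should give the 3',5'-bis(trimethylammoniomethyl) diiodide F3. Warming F3 with KOAc in AcOH at 70 °C should expel trimethylamine through ortho-quinone methides that acetate traps, giving the 3',5'-bis(acetoxymethyl)-2',4'-dihydroxy ketone F4. Acetylation of the two phenols at rt (Ac2O, pyridine, catalytic DMAP) then gives 7 without exposing the acetoxy ketone to heat.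

**Further compounds**
F0 | step 6 | none | none
F1 | step 3 | 2,4-dihydroxy-5-{3-[4-(methanesulfonyloxy)phenyl]propanoyl}benzene-1,3-dicarbaldehyde | O=Cc1cc(C(=O)CCc2ccc(OS(C)(=O)=O)cc2)c(O)c(C=O)c1O
F2 | step 3 | 1-[2,4-dihydroxy-3,5-bis(hydroxymethyl)phenyl]-3-[4-(methanesulfonyloxy)phenyl]propan-1-one | OCc1cc(C(=O)CCc2ccc(OS(C)(=O)=O)cc2)c(O)c(CO)c1O
F3 | step 4 | 1-[2,4-dihydroxy-3,5-bis(trimethylammoniomethyl)phenyl]-3-[4-(methanesulfonyloxy)phenyl]propan-1-one diiodide | C[N+](C)(C)Cc1cc(C(=O)CCc2ccc(OS(C)(=O)=O)cc2)c(O)c(C[N+](C)(C)C)c1O.[I-].[I-]
F4 | step 4 | 1-[3,5-bis(acetoxymethyl)-2,4-dihydroxyphenyl]-3-[4-(methanesulfonyloxy)phenyl]propan-1-one | CC(=O)OCc1cc(C(=O)CCc2ccc(OS(C)(=O)=O)cc2)c(O)c(COC(C)=O)c1O
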